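The runs come from a simulation for an exercise, and the scatter is random.

Millimolar of precatalyst was the unit I reckoned in for this flask, a closed one in which substrate gives target and an isomer of the product.

in all of them: substrate 0.020 M

|  | precatalyst | remark | time |
|---|---|---|---|
| Monday's | 0.11 mM | the very flask that is asked about, followed so far |  |
| Saturday's | 0.22 mM | run made earlier |  |
| flask | 0.11 mM |  | 10 h |

| run | time / h | isomer of the product / % | target / % |
|---|---|---|---|
| Monday's | 0.417 | 55.5 | 30.5 |
| Monday's | 0.667 | 62.0 | 33.8 |
| Monday's | 1.00 | 64.4 | 35.3 |
| Monday's | 2.00 | 64.7 | 35.0 |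
| Monday's | 3.00 | 64.3 | 34.8 |
| Monday's | 5.00 | 64.3 | 35.0 |
| Saturday's | 0.667 | 47.8 | 50.8 |
| Saturday's | 1.33 | 48.8 | 51.7 |
| Saturday's | 2.00 | 48.6 | 51.9 |
| Saturday's | 2.50 | 48.1 | 51.5 |
| Saturday's | 3.00 | 48.6 | 52.0 |
| Saturday's | 4.00 | 47.8 | 51.6 |

(standard deviation of a reading: 0.5 percentage points)

- share of isomer of the product in isomer of the product plus target at 80 s
- share of isomer of the product in isomer of the product plus target at 25 min
- share of isomer of the product in isomer of the product plus target at 10 h
- which of isomer of the product and target there is more of at 10 h



At the bench one reads c(isomer of the product)/c(target) once the readings lie flat, and takes that ratio for the flask. Monday's flask gave 1.85 at 2.00 h, and Saturday's flask gave 0.936 at 2.00 h. Saturday's flask held twice the precatalyst and showed half the ratio, a mark of kinetic rather than thermodynamic control. So I multiplied each ratio by its charge, which gave 0.203 mM and 0.206 mM. I kept their middle, 0.205 mM, and called it the balance loading, the precatalyst charge at which this reckoning puts the ratio at one, with the substrate charge held at 0.020 M. Monday's charge over the balance loading is 0.537, so for Monday's flask I reckoned an isomer share of 65.0% at 25 min and 10 h, with the isomer ahead. The rule has a border, though: it stands on flat readings, and 80 s is 0.0533 of the time of Monday's first reading, so I gave no figure there.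

The forecast put 64.7%, 64.7% and 64.8% at the three times, with isomer of the product ahead, and its last figure lay a little below mine. Its ground was: “Selectivity depends on catalyst loading, so it is kinetic.”

The simulation of Monday's flask gave 59.8%, 64.6% and 64.7%, with isomer of the product ahead. The forecast stood 4.9 percentage points high at 80 s and 0.10 points high at 10 h, both within the margin.

    substrate ⇌ other conformer (K = 2.20, k = 0.0512 min⁻¹)
    substrate + free catalyst → free catalyst + target (k = 1750 M⁻¹ min⁻¹)
    free catalyst + other conformer → free catalyst + isomer of the product (k = 1.00 × 10⁵ M⁻¹ min⁻¹)
    precatalyst ⇌ free catalyst (K = 0.180, k = 0.289 min⁻¹)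
    substrate + free catalyst → spent catalyst (k = 0.973 M⁻¹ min⁻¹)

One reason among others for the isomer share at 10 h in Monday's flask is the way back from free catalyst to precatalyst: the run without it ended at a share of 31.3% against 64.7%. In Monday's flask at that time, free catalyst stood at 14.7% of the catalyst charged, precatalyst at 81.7% and spent catalyst at 3.57%.

For the neighbour flask with 0.280 mM of precatalyst, a charge above the balance loading, the balance loading gives an isomer share of 42.2%. The simulation of that neighbour flask gave 42.4% at 10 h, and at its end target held most of the substrate.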